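**Retrosynthetic overview**
- Lespeflorin B3 is a (2R,3R)-trans-3-hydroxyflavanone. Rings A and B are bought as arenes; ring C (O1–C2–C3–C4–C4a–C8a) is the only ring to be made.
- The route rests on C3 of ring C: an oxygen-bearing sp3 carbon flanked by the C4 carbonyl and by benzylic C2. It maps onto the diazo carbon of a ring A diazomethyl ketone, whose rhodium carbenoid picks up the C3 oxygen from 4-methoxybenzyl alcohol and then C2 from the ring B aldehyde (bonds C3–O and C2–C3, both stereocentres).
- Ring C is closed afterwards at O1–C2 by an invertive Mitsunobu etherification of the syn aldol; the 4-methoxybenzyl and silyl groups come off last.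
- The three prenyl groups are installed early by aromatic Claisen rearrangement of allyl ethers and cross-metathesis with 2-methyl-2-butene; the ring A ester is taken through the acid chloride to the diazoketone.
- Order of ring formation: no ring in the key step; ring C in step 12.

Key step: step 10

Abbreviations: prenyl = 3-methylbut-2-enyl; TBS = tert-butyldimethylsilyl; PMB = 4-methoxybenzyl.

Assumption (remark on the chemistry): the sense of induction of the zirconium–BINOL Lewis acid cannot be assigned with confidence for this substrate class. The (S)-ligand is written on the assumption that it exposes the Re face of the ring B aldehyde; if a model run with MTPA ester analysis shows the opposite sense, the (R)-ligand is used and nothing else changes.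

**Route**

Step 1
Reactants: 1 methyl 2,4-dihydroxybenzoate; 2 allyl bromide
Product: 3 methyl 2,4-bis(allyloxy)benzoate
Conditions: allyl bromide (3 equiv), K2CO3 (3 equiv), DMF, 60 °C
Reagents that add atoms: allyl bromide (2), C=CCBr
Why: Williamson etherification; K2CO3 in warm DMF should alkylate the hydrogen-bonded 2-OH as well as the 4-OH, and the methyl ester is inert.

Step 2
Reactants: 3 methyl 2,4-bis(allyloxy)benzoate
Product: 5 methyl 3,5-diallyl-2,4-dihydroxybenzoate, via monoallyl phenol 4 (not isolated)
Conditions: N,N-diethylaniline, 200 °C, Ar, sealed tube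
Reagents that add atoms: none
Why: Two aromatic Claisen rearrangements ([3,3]-sigmatropic shifts) run in one pot: the 2-O-allyl group can reach only C3 and the 4-O-allyl group C5, and if the 4-O-allyl group takes C3 first, the 2-O-allyl group reaches C5 by the para-Claisen (Claisen then Cope) relay, which for an unsubstituted allyl group delivers the same substituent, so every path (4 is one representative) should end at the 3,5-diallyl compound.

Step 3
Reactants: 5 methyl 3,5-diallyl-2,4-dihydroxybenzoate; 6 2-methyl-2-butene
Product: 7 methyl 2,4-dihydroxy-3,5-diprenylbenzoate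
Conditions: second-generation Grubbs catalyst RuCl2(=CHPh)(H2IMes)(PCy3) (5 mol %), 2-methyl-2-butene/CH2Cl2, 40 °C, sealed tube
Reagents that add atoms: 2-methyl-2-butene (6), CC=C(C)C
Why: Olefin cross-metathesis with a large excess of 2-methyl-2-butene should convert each terminal allyl group into a prenyl group with loss of propene, a standard entry to prenyl arenes that tolerates phenols and esters; the two allyl groups are meta to each other and cannot ring-close.

Step 4
Reactants: 7 methyl 2,4-dihydroxy-3,5-diprenylbenzoate
Product: 8 2,4-dihydroxy-3,5-diprenylbenzoic acid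
Conditions: KOH, MeOH/H2O, 65 °C; then 1 M HCl to pH 3, 0 °C
Reagents that add atoms: potassium hydroxide, [K+].[OH-] (its oxygen becomes the carboxyl OH)
Why: Saponification; the prenyl groups are stable to base, and cold, brief acidification should avoid both decarboxylation of the resorcylic acid and acid-induced chroman formation.

Step 5
Reactants: 8 2,4-dihydroxy-3,5-diprenylbenzoic acid
Product: 11 2-acetoxy-4-(tert-butyldimethylsilyloxy)-3,5-diprenylbenzoic acid, via silyl ester phenol 9 (not isolated), via silyl ester acetate 10 (not isolated)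
Conditions: TBSCl (2.3 equiv), imidazole, DMF, rt; then Ac2O, Et3N, DMAP (cat.), 0 °C to rt; then AcOH/THF/H2O, rt
Reagents that add atoms: tert-butyldimethylsilyl chloride, CC(C)(C)[Si](C)(C)Cl; acetic anhydride, CC(=O)OC(C)=O
Why: Chemoselective silylation (the 2-OH is hydrogen-bonded to the carboxyl carbonyl and stays free while the 4-OH and the CO2H are silylated), then DMAP-catalysed acetylation of the remaining phenol, then mild aqueous-acid hydrolysis that should cleave only the labile silyl ester and leave the aryl silyl ether and the aryl acetate.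

Step 6
Reactants: 11 2-acetoxy-4-(tert-butyldimethylsilyloxy)-3,5-diprenylbenzoic acid
Product: 13 2-acetoxy-4-(tert-butyldimethylsilyloxy)-3,5-diprenylphenyl diazomethyl ketone, via acid chloride 12 (not isolated)
Conditions: 1-chloro-N,N,2-trimethylprop-1-en-1-amine, CH2Cl2, 0 °C to rt; then CH2N2 (excess), Et2O, 0 °C
Reagents that add atoms: 1-chloro-N,N,2-trimethylprop-1-en-1-amine, CC(C)=C(Cl)N(C)C (chlorine of 12); diazomethane, C=[N+]=[N-]
Why: The α-chloroenamine makes the acid chloride without setting HCl free, so prenyl and silyl groups are safe, and C-acylation of diazomethane (first stage of the Arndt–Eistert sequence, established for O-acetylsalicyloyl chloride) should give the diazoketone while excess diazomethane scavenges HCl.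

Step 7
Reactants: 14 4-(allyloxy)benzaldehyde
Product: 15 3-allyl-4-hydroxybenzaldehyde
Conditions: N,N-diethylaniline, 200 °C, Ar
Reagents that add atoms: none
Why: Aromatic Claisen rearrangement to the free ortho position, a well-established conversion for this substrate.

Step 8
Reactants: 15 3-allyl-4-hydroxybenzaldehyde
Product: 16 3-allyl-4-(tert-butyldimethylsilyloxy)benzaldehyde
Conditions: TBSCl, imidazole, DMF, rt
Reagents that add atoms: tert-butyldimethylsilyl chloride, CC(C)(C)[Si](C)(C)Cl
Why: Standard silylation of a phenol; the silyl ether keeps the phenol out of the carbenoid and Mitsunobu steps.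

Step 9
Reactants: 16 3-allyl-4-(tert-butyldimethylsilyloxy)benzaldehyde; 6 2-methyl-2-butene
Product: 17 4-(tert-butyldimethylsilyloxy)-3-prenylbenzaldehyde
Conditions: second-generation Grubbs catalyst RuCl2(=CHPh)(H2IMes)(PCy3) (3 mol %), 2-methyl-2-butene/CH2Cl2, 40 °C, sealed tube
Reagents that add atoms: 2-methyl-2-butene (6), CC=C(C)C
Why: Olefin cross-metathesis as in step 3; aldehydes and aryl silyl ethers are tolerated by the ruthenium carbene.

Step 10
Reactants: 13 2-acetoxy-4-(tert-butyldimethylsilyloxy)-3,5-diprenylphenyl diazomethyl ketone; 18 4-methoxybenzyl alcohol; 17 4-(tert-butyldimethylsilyloxy)-3-prenylbenzaldehyde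
Product: 20 (2R,3S)-1-[2-acetoxy-4-(tert-butyldimethylsilyloxy)-3,5-diprenylphenyl]-3-[4-(tert-butyldimethylsilyloxy)-3-prenylphenyl]-3-hydroxy-2-(4-methoxybenzyloxy)propan-1-one (syn), via oxonium ylide 19 (not isolated)
Conditions: Rh2(OAc)4 (2 mol %), Zr(Ot-Bu)4 (15 mol %), (S)-3,3'-diiodo-BINOL (18 mol %), 4 Å MS, CH2Cl2, −10 °C; 13 added over 2 h to 17 (2 equiv) and 18 (1.2 equiv)
Reagents that add atoms: 4-methoxybenzyl alcohol (18), COc1ccc(CO)cc1
Why: Proposed new method: Rh2(OAc)4 (divalent rhodium) turns 13 into an electrophilic acyl carbenoid, the hydroxyl oxygen of 18 adds to it, and the resulting oxonium ylide 19, in effect a Z-enol whose two oxygens are bridged by the O–H proton, adds through carbon to aldehyde 17 held on the chiral Lewis acid formed from Zr(Ot-Bu)4 (tetravalent zirconium) and the BINOL ligand before the 1,2-proton shift can finish a plain O–H insertion, so the C3–O and C2–C3 bonds (chromanone numbering) are made in one operation. The closest known reaction types are the Rh2(OAc)4/zirconium–BINOL three-component coupling of aryl diazoacetates, alcohols and aldehydes and the Mannich-type trapping by imines of alcohol-derived oxonium ylides from diazoacetophenones under Rh2(OAc)4/chiral phosphoric acid catalysis; the asymmetric aldehyde trapping has not been shown for an acceptor-only diazomethyl ketone, hence the label. No ring is closed. The benzylic carbinol centre (S) is set by the zirconium–BINOL complex, which must deliver the enol to the Re face of 17, and the α-carbon (R) follows from the Z-enol geometry in a closed, zirconium-bridged chair transition state with the aryl group of 17 equatorial, which gives the syn relation. The step needs O–H ylide formation to win over attack of the ortho oxygen, cyclopropanation of the prenyl groups and carbonyl ylide formation, which the acetyl cap on the ortho oxygen, the much higher nucleophilicity of the alcohol and a low stationary carbenoid concentration (slow addition of 13) should secure. It also needs aldehyde capture to outrun the proton shift, which Lewis acid activation of the electron-rich aldehyde, the excess of 17, molecular sieves and low temperature are meant to secure.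

Step 11
Reactants: 20 syn aldol
Product: 21 (2R,3S)-1-[4-(tert-butyldimethylsilyloxy)-2-hydroxy-3,5-diprenylphenyl]-3-[4-(tert-butyldimethylsilyloxy)-3-prenylphenyl]-3-hydroxy-2-(4-methoxybenzyloxy)propan-1-one
Conditions: NH4OAc, MeOH/H2O (4:1), rt
Reagents that add atoms: none
Why: Near-neutral solvolysis of the aryl acetate (activated by the ortho acyl group) should free the phenol while sparing the aryl silyl ethers and the PMB ether and avoiding base-induced retro-aldol cleavage or epimerisation next to the ketone.

Step 12
Reactants: 21 phenol–alcohol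
Product: 22 (2R,3R)-7-(tert-butyldimethylsilyloxy)-2-[4-(tert-butyldimethylsilyloxy)-3-prenylphenyl]-3-(4-methoxybenzyloxy)-6,8-diprenylchroman-4-one
Conditions: PPh3, DIAD, THF, 0 °C to rt
Reagents that add atoms: none
Why: Intramolecular Mitsunobu etherification: the benzylic hydroxyl is activated as its oxyphosphonium ion and displaced by the ortho-acyl phenol (6-exo-tet) with inversion, which turns the (S)-carbinol into C2 (R) and should give the 2,3-trans ring C while C3 is untouched.

Step 13
Reactants: 22 PMB-protected flavanone
Product: 23 (2R,3R)-7-(tert-butyldimethylsilyloxy)-2-[4-(tert-butyldimethylsilyloxy)-3-prenylphenyl]-3-hydroxy-6,8-diprenylchroman-4-one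
Conditions: MgBr2·OEt2, Me2S, CH2Cl2, rt
Reagents that add atoms: none
Why: Chelation-assisted cleavage of the PMB ether: magnesium bridges the C4 carbonyl and the C3 ether oxygen and dimethyl sulfide takes the 4-methoxybenzyl group, conditions that should leave silyl ethers, prenyl groups and both stereocentres alone.

Step 14
Reactants: 23 bis-silyl dihydroflavonol
Product: 24 Lespeflorin B3, (2R,3R)-3,7-dihydroxy-2-(4-hydroxy-3-prenylphenyl)-6,8-diprenylchroman-4-one
Conditions: Bu4NF, AcOH, THF, 0 °C
Reagents that add atoms: none
Why: Fluoride cleavage of the two aryl silyl ethers, buffered with acetic acid so that the base-sensitive trans-dihydroflavonol should neither ring-open, epimerise at C2 nor oxidise to the flavonol.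

**Compound list**

1 | methyl 2,4-dihydroxybenzoate | COC(=O)c1ccc(O)cc1O | starting material
2 | allyl bromide | C=CCBr | starting material
3 | methyl 2,4-bis(allyloxy)benzoate | COC(=O)c1ccc(OCC=C)cc1OCC=C | intermediate
4 | methyl 3-allyl-4-(allyloxy)-2-hydroxybenzoate (representative mono-rearranged phenol, not isolated) | COC(=O)c1ccc(OCC=C)c(CC=C)c1O | intermediate
5 | methyl 3,5-diallyl-2,4-dihydroxybenzoate | COC(=O)c1cc(CC=C)c(O)c(CC=C)c1O | intermediate
6 | 2-methyl-2-butene | CC=C(C)C | starting material
7 | methyl 2,4-dihydroxy-3,5-diprenylbenzoate | COC(=O)c1cc(CC=C(C)C)c(O)c(CC=C(C)C)c1O | intermediate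
8 | 2,4-dihydroxy-3,5-diprenylbenzoic acid | OC(=O)c1cc(CC=C(C)C)c(O)c(CC=C(C)C)c1O | intermediate
9 | tert-butyldimethylsilyl 4-(tert-butyldimethylsilyloxy)-2-hydroxy-3,5-diprenylbenzoate (not isolated) | CC(C)=CCc1cc(C(=O)O[Si](C)(C)C(C)(C)C)c(O)c(CC=C(C)C)c1O[Si](C)(C)C(C)(C)C | intermediate
10 | tert-butyldimethylsilyl 2-acetoxy-4-(tert-butyldimethylsilyloxy)-3,5-diprenylbenzoate (not isolated) | CC(C)=CCc1cc(C(=O)O[Si](C)(C)C(C)(C)C)c(OC(C)=O)c(CC=C(C)C)c1O[Si](C)(C)C(C)(C)C | intermediate
11 | 2-acetoxy-4-(tert-butyldimethylsilyloxy)-3,5-diprenylbenzoic acid | CC(C)=CCc1cc(C(=O)O)c(OC(C)=O)c(CC=C(C)C)c1O[Si](C)(C)C(C)(C)C | intermediate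
12 | 2-acetoxy-4-(tert-butyldimethylsilyloxy)-3,5-diprenylbenzoyl chloride (not isolated) | CC(C)=CCc1cc(C(Cl)=O)c(OC(C)=O)c(CC=C(C)C)c1O[Si](C)(C)C(C)(C)C | intermediate
13 | 2-acetoxy-4-(tert-butyldimethylsilyloxy)-3,5-diprenylphenyl diazomethyl ketone | [N-]=[N+]=CC(=O)c1cc(CC=C(C)C)c(O[Si](C)(C)C(C)(C)C)c(CC=C(C)C)c1OC(C)=O | intermediate
14 | 4-(allyloxy)benzaldehyde | C=CCOc1ccc(C=O)cc1 | starting material
15 | 3-allyl-4-hydroxybenzaldehyde | C=CCc1cc(C=O)ccc1O | intermediate
16 | 3-allyl-4-(tert-butyldimethylsilyloxy)benzaldehyde | C=CCc1cc(C=O)ccc1O[Si](C)(C)C(C)(C)C | intermediate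
17 | 4-(tert-butyldimethylsilyloxy)-3-prenylbenzaldehyde | CC(C)=CCc1cc(C=O)ccc1O[Si](C)(C)C(C)(C)C | intermediate
18 | 4-methoxybenzyl alcohol | COc1ccc(CO)cc1 | starting material
19 | oxonium ylide from the carbenoid of 13 and 18, drawn as enolate–oxonium zwitterion (not isolated) | COc1ccc(C[OH+]C=C([O-])c2cc(CC=C(C)C)c(O[Si](C)(C)C(C)(C)C)c(CC=C(C)C)c2OC(C)=O)cc1 | intermediate
20 | (2R,3S)-1-[2-acetoxy-4-(tert-butyldimethylsilyloxy)-3,5-diprenylphenyl]-3-[4-(tert-butyldimethylsilyloxy)-3-prenylphenyl]-3-hydroxy-2-(4-methoxybenzyloxy)propan-1-one | CC(C)=CCc1cc(ccc1O[Si](C)(C)C(C)(C)C)[C@H](O)[C@@H](OCc1ccc(OC)cc1)C(=O)c1cc(CC=C(C)C)c(O[Si](C)(C)C(C)(C)C)c(CC=C(C)C)c1OC(C)=O | intermediate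
21 | (2R,3S)-1-[4-(tert-butyldimethylsilyloxy)-2-hydroxy-3,5-diprenylphenyl]-3-[4-(tert-butyldimethylsilyloxy)-3-prenylphenyl]-3-hydroxy-2-(4-methoxybenzyloxy)propan-1-one | CC(C)=CCc1cc(ccc1O[Si](C)(C)C(C)(C)C)[C@H](O)[C@@H](OCc1ccc(OC)cc1)C(=O)c1cc(CC=C(C)C)c(O[Si](C)(C)C(C)(C)C)c(CC=C(C)C)c1O | intermediate
22 | (2R,3R)-7-(tert-butyldimethylsilyloxy)-2-[4-(tert-butyldimethylsilyloxy)-3-prenylphenyl]-3-(4-methoxybenzyloxy)-6,8-diprenylchroman-4-one | CC(C)=CCc1cc([C@H]2Oc3c(cc(CC=C(C)C)c(O[Si](C)(C)C(C)(C)C)c3CC=C(C)C)C(=O)[C@@H]2OCc2ccc(OC)cc2)ccc1O[Si](C)(C)C(C)(C)C | intermediate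
23 | (2R,3R)-7-(tert-butyldimethylsilyloxy)-2-[4-(tert-butyldimethylsilyloxy)-3-prenylphenyl]-3-hydroxy-6,8-diprenylchroman-4-one | CC(C)=CCc1cc([C@H]2Oc3c(cc(CC=C(C)C)c(O[Si](C)(C)C(C)(C)C)c3CC=C(C)C)C(=O)[C@@H]2O)ccc1O[Si](C)(C)C(C)(C)C | intermediate
24 | Lespeflorin B3 | CC(C)=CCc1cc([C@H]2Oc3c(cc(CC=C(C)C)c(O)c3CC=C(C)C)C(=O)[C@@H]2O)ccc1O | target

**Step count and risks**

Total step count: 14. Longest linear sequence: 11 steps (steps 1–6, then 10–14); the ring B aldehyde is made in 3 steps (7–9).

Steps most likely to fail:

1. Step 10 (three-component coupling). The 1,2-proton shift of the ylide may outrun capture by the electron-rich aldehyde, so that plain O–H insertion dominates, or capture may occur with poor facial or syn/anti control. The fallback makes the two bonds one after the other by known reactions; it sets out from 13 and comes back at 20. Rh2(OAc)4 and 18 alone in CH2Cl2 should give, by ordinary O–H insertion, 1-[2-acetoxy-4-(tert-butyldimethylsilyloxy)-3,5-diprenylphenyl]-2-(4-methoxybenzyloxy)ethanone F1. Soft enolisation with Me3SiOTf and Et3N should give its (Z)-trimethylsilyl enol ether F2. A Mukaiyama aldol addition of F2 to 17 follows, catalysed by the chiral acyloxyborane made from BH3·THF and a mono-2-O-(2,6-diisopropoxybenzoyl)tartaric acid; this catalyst type is syn-selective for enol silanes of aryl ketones with aromatic aldehydes whatever the enol geometry. Dilute acid work-up removes the trimethylsilyl group and returns 20; the tartaric acid antipode is chosen by the same MTPA check.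

2. Step 12 (Mitsunobu closure). The activated benzylic C–O bond may ionise before the phenol attacks, because the para-silyloxy group stabilises the cation, so that stereospecificity at C2 leaks; the oxyphosphonium ion may also eliminate to the enone. The fallback gives up the invertive displacement and closes ring C under thermodynamic control; it sets out from 21 and comes back at 22 and makes no new compound (F0). Catalytic camphorsulfonic acid with 4 Å MS in CH2Cl2 (0 °C to rt) ionises the benzylic alcohol on purpose. The phenol captures the cation, and because C3 is not enolised under these conditions it should direct both the kinetic closure and any reversible reopening to the 2,3-trans isomer, in which the aryl and PMB-oxy groups are both equatorial. The free phenol next to the C8 prenyl group must be watched for chroman formation.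

3. Step 11 (deacetylation). Retro-aldol cleavage or epimerisation α to the ketone may set in once a base or nucleophile meets the β-hydroxy ketone, and an aryl silyl group may be lost. The fallback blocks the retro-aldol path before the phenol is freed; it sets out from 20 and comes back at 21. Et3SiOTf and 2,6-lutidine in CH2Cl2 at −78 °C should give the benzylic triethylsilyl ether of 20, F3. Brief K2CO3 in MeOH at 0 °C removes the acetate to give the corresponding phenol F4, since no β-alkoxide can form. HF·pyridine buffered with pyridine in THF at 0 °C then removes the alkyl triethylsilyl ether in preference to the aryl TBS ethers and returns 21.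

**Further compounds**

F1 | step 10 | 1-[2-acetoxy-4-(tert-butyldimethylsilyloxy)-3,5-diprenylphenyl]-2-(4-methoxybenzyloxy)ethanone | COc1ccc(COCC(=O)c2cc(CC=C(C)C)c(O[Si](C)(C)C(C)(C)C)c(CC=C(C)C)c2OC(C)=O)cc1
F2 | step 10 | (Z)-1-[2-acetoxy-4-(tert-butyldimethylsilyloxy)-3,5-diprenylphenyl]-2-(4-methoxybenzyloxy)-1-(trimethylsilyloxy)ethene | COc1ccc(CO/C=C(\O[Si](C)(C)C)c2cc(CC=C(C)C)c(O[Si](C)(C)C(C)(C)C)c(CC=C(C)C)c2OC(C)=O)cc1
F0 | step 12 | none | none
F3 | step 11 | (2R,3S)-1-[2-acetoxy-4-(tert-butyldimethylsilyloxy)-3,5-diprenylphenyl]-3-[4-(tert-butyldimethylsilyloxy)-3-prenylphenyl]-2-(4-methoxybenzyloxy)-3-(triethylsilyloxy)propan-1-one | CC(C)=CCc1cc(ccc1O[Si](C)(C)C(C)(C)C)[C@H](O[Si](CC)(CC)CC)[C@@H](OCc1ccc(OC)cc1)C(=O)c1cc(CC=C(C)C)c(O[Si](C)(C)C(C)(C)C)c(CC=C(C)C)c1OC(C)=O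
F4 | step 11 | (2R,3S)-1-[4-(tert-butyldimethylsilyloxy)-2-hydroxy-3,5-diprenylphenyl]-3-[4-(tert-butyldimethylsilyloxy)-3-prenylphenyl]-2-(4-methoxybenzyloxy)-3-(triethylsilyloxy)propan-1-one | CC(C)=CCc1cc(ccc1O[Si](C)(C)C(C)(C)C)[C@H](O[Si](CC)(CC)CC)[C@@H](OCc1ccc(OC)cc1)C(=O)c1cc(CC=C(C)C)c(O[Si](C)(C)C(C)(C)C)c(CC=C(C)C)c1O
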